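Everything rests on cutting the pyrrole ring at C2–C3 and C4–C5 (Barton–Zard logic). The target has the formyl carbon on C2, the docosyl chain on the adjacent C3 and only hydrogen on C4 and C5; this pattern maps onto an isocyanoacetyl unit (ring nitrogen, C2, C5 and the carbonyl carbon) plus a terminal 1-nitroalkene (C3 with its chain, and C4). The key step forms both C–C bonds, closes the pyrrole ring and aromatises it by loss of nitrite in one operation. Its precursors are racemic 1-nitrotetracosan-2-yl acetate, which releases the nitroalkene in the flask, and the Weinreb amide of isocyanoacetic acid, so the aldehyde is reached afterwards by a single hydride reduction.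

Key step: step 6

Remark on the chemistry: compounds 4 and 5 are racemic at the carbinol carbon and 10 is taken as the E isomer; neither element reaches the target, which has no stereocentre.

Step 1
Reactants: 1 1-tricosanol
Product: 2 tricosanal
Conditions: TEMPO (0.1 equiv), PhI(OAc)2 (1.1 equiv), CH2Cl2, 35 °C; aq. Na2S2O3 wash; used promptly
Reagents that add atoms: none
Why: TEMPO-catalysed alcohol oxidation with PhI(OAc)2 as terminal oxidant should stop at the aldehyde under anhydrous conditions, and gentle warming keeps the waxy alcohol in solution.

Step 2
Reactants: 2 tricosanal, 3 nitromethane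
Product: 4 rac-1-nitrotetracosan-2-ol
Conditions: MeNO2 (10 equiv), DBU (0.1 equiv), THF, 0 °C to rt; AcOH quench
Reagents that add atoms: none
Why: Henry (nitroaldol) addition of the nitronate to the unhindered aldehyde, where excess nitromethane and only catalytic base should suppress dehydration and double addition; the carbinol centre forms as a racemate and is erased in step 6.

Step 3
Reactants: 4 rac-1-nitrotetracosan-2-ol
Product: 5 rac-1-nitrotetracosan-2-yl acetate
Conditions: Ac2O (2 equiv), pyridine (2.5 equiv), CH2Cl2, 0 °C to rt
Reagents that add atoms: acetic anhydride, CC(=O)OC(C)=O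
Why: O-acetylation of the secondary alcohol gives a storable leaving group for the later elimination; pyridine is too weak a base to cause much elimination at this temperature, and any nitroalkene formed converges in step 6.

Step 4
Reactants: 6 N-formylglycine, 7 N,O-dimethylhydroxylamine hydrochloride
Product: 8 2-formamido-N-methoxy-N-methylacetamide
Conditions: EDC hydrochloride (1.2 equiv), N-methylmorpholine (2.2 equiv), CH2Cl2/MeCN, 0 °C to rt; concentrate and filter through silica without aqueous extraction
Reagents that add atoms: none
Why: Carbodiimide amide coupling, free of racemisation issues because glycine has no stereocentre, with a non-aqueous isolation because the small amide is water-soluble.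

Step 5
Reactants: 8 2-formamido-N-methoxy-N-methylacetamide
Product: 9 2-isocyano-N-methoxy-N-methylacetamide
Conditions: POCl3 (1.1 equiv), Et3N (3 equiv), CH2Cl2, −20 to 0 °C; cold aq. Na2CO3, CH2Cl2 extraction
Reagents that add atoms: none
Why: Dehydration of an N-monosubstituted formamide to the isocyanide (Ugi isocyanide synthesis), under cold basic conditions that leave the Weinreb amide untouched.

Step 6
Reactants: 5 rac-1-nitrotetracosan-2-yl acetate, 9 2-isocyano-N-methoxy-N-methylacetamide
Product: 11 3-docosyl-N-methoxy-N-methyl-1H-pyrrole-2-carboxamide, via (E)-1-nitrotetracos-1-ene 10 (not isolated)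
Conditions: 9 (1.1 equiv), DBU (2.5 equiv), THF, 0 °C; 5 in warm THF added slowly; then rt
Reagents that add atoms: none
Why: DBU expels acetate from 5 by E1cB to give nitroalkene 10 and deprotonates the CH2 of isocyanide 9, whose carbanion adds in Michael fashion to the chain-bearing carbon of 10 (the C2–C3 bond). The nitronate carbon then attacks the isocyanide carbon in a 5-endo-dig closure (the C4–C5 bond) to give a pyrroline, which loses nitrite and undergoes a proton shift to the aromatic 1H-pyrrole. This is the Barton–Zard pyrrole synthesis, run with an isocyanoacetamide in place of the usual isocyanoacetate ester, a known variation. No stereocentre is created that survives, since the carbinol centre of 5 and the alkene geometry of 10 both vanish on aromatisation. The only selectivity needed is regiochemical, docosyl on C3 next to the amide-bearing C2, and the polarisation of the nitroalkene secures it because its sole electrophilic carbon is the one carrying the chain. Slow addition of 5 keeps free 10 dilute, so that Michael addition should outrun base-induced oligomerisation.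

Step 7
Reactants: 11 3-docosyl-N-methoxy-N-methyl-1H-pyrrole-2-carboxamide
Product: 12 3-docosyl-1H-pyrrole-2-carbaldehyde
Conditions: LiAlH4 (1.5 equiv), THF, 0 °C; then 1 M aq. HCl, 0 °C
Reagents that add atoms: none
Why: Weinreb amide reduction, in which the first hydride is spent on the pyrrole N–H and the next adds to the carbonyl to give a chelated N-methoxy aluminate that should persist until hydrolysis, so the aldehyde is released only on work-up.

Compound list
1 | 1-tricosanol | CCCCCCCCCCCCCCCCCCCCCCCO | starting material
2 | tricosanal | CCCCCCCCCCCCCCCCCCCCCCC=O | intermediate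
3 | nitromethane | C[N+](=O)[O-] | starting material
4 | rac-1-nitrotetracosan-2-ol | CCCCCCCCCCCCCCCCCCCCCCC(O)C[N+](=O)[O-] | intermediate
5 | rac-1-nitrotetracosan-2-yl acetate | CCCCCCCCCCCCCCCCCCCCCCC(OC(C)=O)C[N+](=O)[O-] | intermediate
6 | N-formylglycine | O=CNCC(=O)O | starting material
7 | N,O-dimethylhydroxylamine hydrochloride | CNOC.Cl | starting material
8 | 2-formamido-N-methoxy-N-methylacetamide | O=CNCC(=O)N(C)OC | intermediate
9 | 2-isocyano-N-methoxy-N-methylacetamide | [C-]#[N+]CC(=O)N(C)OC | intermediate
10 | (E)-1-nitrotetracos-1-ene, formed in the flask in step 6 | CCCCCCCCCCCCCCCCCCCCCC/C=C/[N+](=O)[O-] | intermediate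
11 | 3-docosyl-N-methoxy-N-methyl-1H-pyrrole-2-carboxamide | CCCCCCCCCCCCCCCCCCCCCCc1cc[nH]c1C(=O)N(C)OC | intermediate
12 | 3-docosyl-1H-pyrrole-2-carbaldehyde | CCCCCCCCCCCCCCCCCCCCCCc1cc[nH]c1C=O | target

Total step count: 7
Longest linear sequence: 5 steps (steps 1, 2, 3, 6, 7 from 1-tricosanol); the isocyanide arm adds 2 steps (4, 5).

Steps most likely to fail

Step 6. Deprotonation of the amide-type isocyanide may be too slow, so that the nitroalkene released in the flask oligomerises under base before it is intercepted. The fallback keeps the same ring construction but installs the Weinreb amide after the ring is made. It sets out from 5, which with commercial ethyl isocyanoacetate (more acidic CH2) and DBU in THF should give ethyl 3-docosyl-1H-pyrrole-2-carboxylate F1. Saponification (NaOH, EtOH/THF/H2O, reflux, then cold aq. KHSO4) would give 3-docosyl-1H-pyrrole-2-carboxylic acid F2. Coupling of this acid with 7 (EDC hydrochloride, N-methylmorpholine, CH2Cl2) comes back to the route at 11.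

Step 7. The N-metallated pyrrole may slow hydride delivery, or may push the aluminate adduct to collapse before work-up, which would lead to reduction beyond the aldehyde stage. The fallback sets out from 11 and removes the N–H first. Boc2O with catalytic DMAP in MeCN/THF should give tert-butyl 3-docosyl-2-[methoxy(methyl)carbamoyl]pyrrole-1-carboxylate F3. Its amide is no longer tied to a pyrrolide and would be reduced with i-Bu2AlH in THF at −40 °C to tert-butyl 3-docosyl-2-formylpyrrole-1-carboxylate F4. Cleavage of the carbamate with CF3CO2H in CH2Cl2 comes back to the route at 12.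

Step 5. The small polar isocyanide may be lost to the aqueous phase on work-up, or may polymerise on concentration after the dehydration. The fallback sets out from 7 and avoids the formamide altogether. Commercial ethyl isocyanoacetate is saponified (KOH, EtOH, 0 °C) to potassium 2-isocyanoacetate F5, collected as a solid. This salt is coupled with 7 (EDC hydrochloride, HOBt, N-methylmorpholine, DMF, 0 °C to rt), which comes back to the route at 9.

Further compounds
F1 | step 6 | ethyl 3-docosyl-1H-pyrrole-2-carboxylate | CCCCCCCCCCCCCCCCCCCCCCc1cc[nH]c1C(=O)OCC
F2 | step 6 | 3-docosyl-1H-pyrrole-2-carboxylic acid | CCCCCCCCCCCCCCCCCCCCCCc1cc[nH]c1C(=O)O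
F3 | step 7 | tert-butyl 3-docosyl-2-[methoxy(methyl)carbamoyl]pyrrole-1-carboxylate | CCCCCCCCCCCCCCCCCCCCCCc1ccn(C(=O)OC(C)(C)C)c1C(=O)N(C)OC
F4 | step 7 | tert-butyl 3-docosyl-2-formylpyrrole-1-carboxylate | CCCCCCCCCCCCCCCCCCCCCCc1ccn(C(=O)OC(C)(C)C)c1C=O
F5 | step 5 | potassium 2-isocyanoacetate | [C-]#[N+]CC(=O)[O-].[K+]
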